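Ring D (the hydroxy-dimethylpyran on ring B) is closed last, on the finished flavan, by a thermal propargyl Claisen / ortho-quinone methide / oxa-6π cascade; the C3'' hydroxyl is then set by Jacobsen epoxidation and hydride opening.

**Retrosynthetic overview**
1. Ring D last: O4' of ring B has one free ortho carbon (C5'), and C4''–C3''–C2''(Me2) bridges C5' back to O4'. This is the retron of an aryl 1,1-dimethylpropargyl ether (Claisen shift to C5', 1,5-H shift to an ortho-quinone methide, oxa-6π closure). The 7-OH / C6-(1,1-dimethylallyl) pair of ring A is the Claisen retron of a 7-O-prenyl ether and is set in the same heating.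
2. C3''–OH: Jacobsen epoxidation of the new C3''=C4'' bond, then hydride opening at benzylic C4''.
3. Ring C before it: CBS reduction of a dihydrochalcone gives the (S)-carbinol; intramolecular Pd-catalysed C–O coupling onto the ring-A bromide forms O1–C8a with retention.
4. Dihydrochalcone: Claisen–Schmidt condensation of ring-B acetophenone 8 with ring-A aldehyde 2, then copper hydride 1,4-reduction; the 6'-prenyl group enters by Stille coupling; 4'-O-SEM (temporary) and 3'-O-MOM keep the catechol oxygens apart.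
5. Order of ring formation: A and B bought, C in step 10, D in step 13 (temporary oxirane on D made in step 14 and opened in step 15).

Key step: step 13

Remark: flavan numbering is used (O1, C2–C4, C4a–C8a; ring B C1'–C6' with C1' on C2, 3'-OH, O4', C5', 6'-prenyl; ring D O1''–C2''(Me2)–C3''–C4'' fused at C4'/C5'; prenyl = 3-methylbut-2-en-1-yl); the target is read as (2S,3''S), and 1 and 3 are taken as catalogue compounds.

**Step 1**
Reactants: 1 2-bromo-4-hydroxybenzaldehyde
Product: 2 2-bromo-4-(prenyloxy)benzaldehyde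
Conditions: prenyl bromide, K2CO3, DMF, rt
Reagents that add atoms: 1-bromo-3-methylbut-2-ene, CC(C)=CCBr
Why: Williamson ether synthesis on the only phenol; the ether is both the 7-O protecting group and the latent C6 side chain.

**Step 2**
Reactants: 3 2-bromo-4,5-dihydroxybenzaldehyde
Product: 4 2-bromo-5-hydroxy-4-{[2-(trimethylsilyl)ethoxy]methoxy}benzaldehyde
Conditions: SEMCl (1.0 equiv), K2CO3 (1.0 equiv), DMF, 0 °C
Reagents that add atoms: 2-(trimethylsilyl)ethoxymethyl chloride, C[Si](C)(C)CCOCCl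
Why: Williamson-type O-alkylation that should be selective because the 4-OH para to the formyl group is the more acidic phenol and is the one deprotonated by one equivalent of base.

**Step 3**
Reactants: 4 2-bromo-5-hydroxy-4-{[2-(trimethylsilyl)ethoxy]methoxy}benzaldehyde
Product: 5 2-bromo-5-(methoxymethoxy)-4-{[2-(trimethylsilyl)ethoxy]methoxy}benzaldehyde
Conditions: MOMCl, K2CO3, acetone, rt
Reagents that add atoms: chloromethyl methyl ether, COCCl
Why: Williamson-type MOM protection of the remaining phenol; an acetal is chosen for O3' because it cannot migrate to the neighbouring O4' phenoxide freed in step 11.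

**Step 4**
Reactants: 5 2-bromo-5-(methoxymethoxy)-4-{[2-(trimethylsilyl)ethoxy]methoxy}benzaldehyde
Product: 6 5-(methoxymethoxy)-2-prenyl-4-{[2-(trimethylsilyl)ethoxy]methoxy}benzaldehyde
Conditions: tributyl(prenyl)stannane, Pd(PPh3)4 (5 mol%), DMF, 90 °C
Reagents that add atoms: tributyl(3-methylbut-2-en-1-yl)stannane, CC(C)=CC[Sn](CCCC)(CCCC)CCCC
Why: Stille coupling at the bromide activated by the ortho formyl group; reductive elimination at the less hindered primary terminus should give the linear prenyl arene, and the stannane does not add to the aldehyde.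

**Step 5**
Reactants: 6 5-(methoxymethoxy)-2-prenyl-4-{[2-(trimethylsilyl)ethoxy]methoxy}benzaldehyde
Product: 7 racemic 1-[5-(methoxymethoxy)-2-prenyl-4-{[2-(trimethylsilyl)ethoxy]methoxy}phenyl]ethan-1-ol
Conditions: MeMgBr, THF, −78 °C; aq NH4Cl
Reagents that add atoms: methylmagnesium bromide, C[Mg]Br
Why: Grignard addition to the aldehyde; the new stereocentre is racemic and is removed in step 6.

**Step 6**
Reactants: 7 racemic 1-[5-(methoxymethoxy)-2-prenyl-4-{[2-(trimethylsilyl)ethoxy]methoxy}phenyl]ethan-1-ol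
Product: 8 1-[5-(methoxymethoxy)-2-prenyl-4-{[2-(trimethylsilyl)ethoxy]methoxy}phenyl]ethan-1-one
Conditions: Dess–Martin periodinane, CH2Cl2, rt
Reagents that add atoms: none
Why: Dess–Martin oxidation of the benzylic alcohol to the methyl ketone under neutral conditions that leave the prenyl alkene and both acetals alone.

**Step 7**
Reactants: 8 1-[5-(methoxymethoxy)-2-prenyl-4-{[2-(trimethylsilyl)ethoxy]methoxy}phenyl]ethan-1-one and 2 2-bromo-4-(prenyloxy)benzaldehyde
Product: 9 (E)-3-[2-bromo-4-(prenyloxy)phenyl]-1-[5-(methoxymethoxy)-2-prenyl-4-{[2-(trimethylsilyl)ethoxy]methoxy}phenyl]prop-2-en-1-one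
Conditions: KOH, EtOH, rt
Reagents that add atoms: none
Why: Claisen–Schmidt condensation of a methyl ketone with a non-enolisable aldehyde; all protecting groups are ethers or acetals and are stable to hydroxide.

**Step 8**
Reactants: 9 (E)-3-[2-bromo-4-(prenyloxy)phenyl]-1-[5-(methoxymethoxy)-2-prenyl-4-{[2-(trimethylsilyl)ethoxy]methoxy}phenyl]prop-2-en-1-one
Product: 10 3-[2-bromo-4-(prenyloxy)phenyl]-1-[5-(methoxymethoxy)-2-prenyl-4-{[2-(trimethylsilyl)ethoxy]methoxy}phenyl]propan-1-one
Conditions: [(Ph3P)CuH]6 (5 mol%), PhMe2SiH, t-BuOH, toluene, rt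
Reagents that add atoms: none
Why: Copper hydride conjugate reduction (Stryker type), which reduces only the enone C=C and spares the isolated alkenes, the aryl bromide and the ketone.

**Step 9**
Reactants: 10 3-[2-bromo-4-(prenyloxy)phenyl]-1-[5-(methoxymethoxy)-2-prenyl-4-{[2-(trimethylsilyl)ethoxy]methoxy}phenyl]propan-1-one
Product: 11 (1S)-3-[2-bromo-4-(prenyloxy)phenyl]-1-[5-(methoxymethoxy)-2-prenyl-4-{[2-(trimethylsilyl)ethoxy]methoxy}phenyl]propan-1-ol
Conditions: (R)-Me-CBS oxazaborolidine (20 mol%), catecholborane, toluene, −78 °C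
Reagents that add atoms: none
Why: Corey–Bakshi–Shibata reduction with the aryl group as the large and the CH2CH2Ar chain as the small substituent, so the (R)-catalyst should give the (S)-carbinol (the future C2); catecholborane does not hydroborate the alkenes at this temperature.

**Step 10**
Reactants: 11 (1S)-3-[2-bromo-4-(prenyloxy)phenyl]-1-[5-(methoxymethoxy)-2-prenyl-4-{[2-(trimethylsilyl)ethoxy]methoxy}phenyl]propan-1-ol
Product: 12 (2S)-3'-(methoxymethoxy)-6'-prenyl-7-(prenyloxy)-4'-{[2-(trimethylsilyl)ethoxy]methoxy}flavan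
Conditions: Pd(OAc)2 (3 mol%), 2-(di-tert-butylphosphino)-1,1'-binaphthyl (4 mol%), Cs2CO3, toluene, 70 °C
Reagents that add atoms: none
Why: Buchwald-type intramolecular palladium-catalysed aryl etherification closes ring C through the O1–C8a bond, so no bond to the carbinol carbon is broken and C2 keeps its (S) configuration; this avoids an SN2 displacement at a hindered benzylic centre that is para to an oxygen.

**Step 11**
Reactants: 12 (2S)-3'-(methoxymethoxy)-6'-prenyl-7-(prenyloxy)-4'-{[2-(trimethylsilyl)ethoxy]methoxy}flavan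
Product: 13 (2S)-4'-hydroxy-3'-(methoxymethoxy)-6'-prenyl-7-(prenyloxy)flavan
Conditions: TBAF, THF/DMPU, 60 °C; aq NH4Cl
Reagents that add atoms: none
Why: Fluoride-induced fragmentation of the aryl SEM ether frees only O4'; the MOM acetal, the prenyl ether and the alkenes are inert to fluoride.

**Step 12**
Reactants: 13 (2S)-4'-hydroxy-3'-(methoxymethoxy)-6'-prenyl-7-(prenyloxy)flavan
Product: 14 (2S)-3'-(methoxymethoxy)-4'-[(2-methylbut-3-yn-2-yl)oxy]-6'-prenyl-7-(prenyloxy)flavan
Conditions: 3-chloro-3-methylbut-1-yne, CuCl2·2H2O (cat.), DBU, MeCN, 0 °C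
Reagents that add atoms: 3-chloro-3-methylbut-1-yne, C#CC(C)(C)Cl
Why: Copper-catalysed O-propargylation of a phenol with a tertiary propargylic chloride, the standard way to aryl 1,1-dimethylpropargyl ethers, on the only free OH.

**Step 13**
Reactants: 14 (2S)-3'-(methoxymethoxy)-4'-[(2-methylbut-3-yn-2-yl)oxy]-6'-prenyl-7-(prenyloxy)flavan
Product: 18 (2S)-7-acetoxy-6-(2-methylbut-3-en-2-yl)-3'-(methoxymethoxy)-6'-prenylflavan with ring D as 2,2-dimethyl-2H-pyran on C4'/C5', via ortho-quinone methide 15 (not isolated), via chromene prenyl ether 16 (not isolated), via chromene phenol 17 (not isolated)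
Conditions: PhNEt2, 190 °C (sealed tube); then Ac2O, DMAP, rt
Reagents that add atoms: acetic anhydride, CC(=O)OC(C)=O
Why: On heating, the 1,1-dimethylpropargyl ether on O4' undergoes a [3,3] shift to C5' (the only free ortho carbon, since C3' carries OMOM), the allenyl dienone enolises, a 1,5-hydrogen shift gives the ortho-quinone methide 15, and oxa-6π electrocyclisation closes ring D as the 2,2-dimethyl-2H-chromene 16, so the C5'–C4'' and O1''–C2'' bonds of the ring are made in one operation. The closest known reaction type is the thermal propargyl Claisen route to 2,2-dimethylchromenes, run here in the same pot as the aromatic Claisen rearrangement of an aryl prenyl ether, which at the higher temperature moves the 7-O-prenyl group with allylic inversion to C6 and frees the 7-OH (17). Ring D is closed by a thermal disrotatory 6π electrocyclisation of the 1-oxatriene O4'=C4'–C5'=C4''–C3''=C2'', and it closes after ring C and before the ring-A shift because the propargyl ether rearranges well below the temperature needed for the prenyl ether. No stereocentre is created: no bond to C2 is broken, and C3'' is set in step 14. The selectivity needed is C6 over C8 in ring A, which rests on C6 being para to O1 and flanked by one substituent only, while C8 lies between two oxygen-bearing carbons. Acetylation in the same flask caps the hindered 7-OH so that it cannot cyclise onto the new side chain or be oxidised in step 14.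

**Step 14**
Reactants: 18 (2S)-7-acetoxy-6-(2-methylbut-3-en-2-yl)-3'-(methoxymethoxy)-6'-prenylflavan with ring D as 2,2-dimethyl-2H-pyran
Product: 19 (2S,3''S,4''S)-3'',4''-epoxide of 18
Conditions: (S,S)-(salen)MnCl (Jacobsen catalyst, salen = N,N'-bis(3,5-di-tert-butylsalicylidene)cyclohexane-1,2-diamine dianion, 5 mol%), NMO, mCPBA, CH2Cl2, −78 °C
Reagents that add atoms: 3-chloroperoxybenzoic acid, OOC(=O)c1cccc(Cl)c1
Why: Jacobsen epoxidation, for which 2,2-dimethylchromenes are the model substrates; the trivalent manganese salen catalyst should transfer oxygen to the cis, aryl-conjugated C3''=C4'' bond much faster than to the isolated prenyl and vinyl groups, and the (S,S)-catalyst should set the (3''S,4''S)-oxide under catalyst control.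

**Step 15**
Reactants: 19 (2S,3''S,4''S)-3'',4''-epoxide of 18
Product: 20 (2S,3''S)-3'-O-methoxymethyl ether of the target
Conditions: LiAlH4, THF, 0 °C to rt
Reagents that add atoms: none
Why: SN2 hydride opening of the oxirane at benzylic C4'' (C3'' is neopentyl-like next to the quaternary C2''), which leaves the oxygen on C3'' with its configuration untouched, while the same reagent cleaves the aryl acetate.

**Step 16**
Reactants: 20 (2S,3''S)-3'-O-methoxymethyl ether of the target
Product: 21 target, (3S)-6-[(2S)-7-hydroxy-6-(2-methylbut-3-en-2-yl)-3,4-dihydro-2H-chromen-2-yl]-2,2-dimethyl-5-prenyl-3,4-dihydro-2H-chromene-3,8-diol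
Conditions: HCl (cat.), MeOH, 40 °C
Reagents that add atoms: none
Why: Acid-catalysed transacetalisation removes the MOM group; the conditions are mild because the 6'-prenyl group has no ortho hydroxyl to cyclise onto and the 1,1-dimethylallyl alkene is monosubstituted and slow to protonate.

**Compound list**
1 | 2-bromo-4-hydroxybenzaldehyde | O=Cc1ccc(O)cc1Br | starting material
2 | 2-bromo-4-[(3-methylbut-2-en-1-yl)oxy]benzaldehyde | O=Cc1ccc(OCC=C(C)C)cc1Br | intermediate
3 | 2-bromo-4,5-dihydroxybenzaldehyde | O=Cc1cc(O)c(O)cc1Br | starting material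
4 | 2-bromo-5-hydroxy-4-{[2-(trimethylsilyl)ethoxy]methoxy}benzaldehyde | O=Cc1cc(O)c(OCOCC[Si](C)(C)C)cc1Br | intermediate
5 | 2-bromo-5-(methoxymethoxy)-4-{[2-(trimethylsilyl)ethoxy]methoxy}benzaldehyde | O=Cc1cc(OCOC)c(OCOCC[Si](C)(C)C)cc1Br | intermediate
6 | 5-(methoxymethoxy)-2-(3-methylbut-2-en-1-yl)-4-{[2-(trimethylsilyl)ethoxy]methoxy}benzaldehyde | O=Cc1cc(OCOC)c(OCOCC[Si](C)(C)C)cc1CC=C(C)C | intermediate
7 | racemic 1-[5-(methoxymethoxy)-2-(3-methylbut-2-en-1-yl)-4-{[2-(trimethylsilyl)ethoxy]methoxy}phenyl]ethan-1-ol | CC(O)c1cc(OCOC)c(OCOCC[Si](C)(C)C)cc1CC=C(C)C | intermediate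
8 | 1-[5-(methoxymethoxy)-2-(3-methylbut-2-en-1-yl)-4-{[2-(trimethylsilyl)ethoxy]methoxy}phenyl]ethan-1-one | CC(=O)c1cc(OCOC)c(OCOCC[Si](C)(C)C)cc1CC=C(C)C | intermediate
9 | (E)-chalcone from 8 and 2 (ring-A 2-bromo-4-prenyloxyphenyl on the alkene carbon; ring-B aryl on the carbonyl) | O=C(/C=C/c1ccc(OCC=C(C)C)cc1Br)c1cc(OCOC)c(OCOCC[Si](C)(C)C)cc1CC=C(C)C | intermediate
10 | dihydrochalcone, the 1,3-diarylpropan-1-one from 9 | O=C(CCc1ccc(OCC=C(C)C)cc1Br)c1cc(OCOC)c(OCOCC[Si](C)(C)C)cc1CC=C(C)C | intermediate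
11 | (1S)-1,3-diarylpropan-1-ol from 10 | O[C@H](c1cc(OCOC)c(OCOCC[Si](C)(C)C)cc1CC=C(C)C)CCc1ccc(OCC=C(C)C)cc1Br | intermediate
12 | (2S)-flavan: 7-O-prenyl, 3'-OMOM, 4'-OSEM, 6'-prenyl | CC(C)=CCOc1ccc2c(c1)O[C@H](c1cc(OCOC)c(OCOCC[Si](C)(C)C)cc1CC=C(C)C)CC2 | intermediate
13 | (2S)-flavan: 7-O-prenyl, 3'-OMOM, 4'-OH, 6'-prenyl | CC(C)=CCOc1ccc2c(c1)O[C@H](c1cc(OCOC)c(O)cc1CC=C(C)C)CC2 | intermediate
14 | (2S)-flavan: 7-O-prenyl, 3'-OMOM, 4'-O-(2-methylbut-3-yn-2-yl), 6'-prenyl | CC(C)=CCOc1ccc2c(c1)O[C@H](c1cc(OCOC)c(OC(C)(C)C#C)cc1CC=C(C)C)CC2 | intermediate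
15 | ortho-quinone methide (not isolated): ring B as 2,5-dienone with C4'=O and C5'=CH–CH=CMe2 | CC(C)=CCOc1ccc2c(c1)O[C@H](C1=C(CC=C(C)C)C(=CC=C(C)C)C(=O)C(OCOC)=C1)CC2 | intermediate
16 | chromene prenyl ether (not isolated): ring D closed as 2,2-dimethyl-2H-pyran, 7-O-prenyl intact | CC(C)=CCOc1ccc2c(c1)O[C@H](c1cc(OCOC)c3c(c1CC=C(C)C)C=CC(C)(C)O3)CC2 | intermediate
17 | chromene phenol (not isolated): 7-OH, 6-(2-methylbut-3-en-2-yl) | C=CC(C)(C)c1cc2c(cc1O)O[C@H](c1cc(OCOC)c3c(c1CC=C(C)C)C=CC(C)(C)O3)CC2 | intermediate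
18 | 7-acetate of 17 | C=CC(C)(C)c1cc2c(cc1OC(C)=O)O[C@H](c1cc(OCOC)c3c(c1CC=C(C)C)C=CC(C)(C)O3)CC2 | intermediate
19 | (2S,3''S,4''S)-3'',4''-epoxide of 18 | C=CC(C)(C)c1cc2c(cc1OC(C)=O)O[C@H](c1cc(OCOC)c3c(c1CC=C(C)C)[C@@H]4O[C@@H]4C(C)(C)O3)CC2 | intermediate
20 | (2S,3''S)-3'-O-methoxymethyl ether of the target | C=CC(C)(C)c1cc2c(cc1O)O[C@H](c1cc(OCOC)c3c(c1CC=C(C)C)C[C@H](O)C(C)(C)O3)CC2 | intermediate
21 | (3S)-6-[(2S)-7-hydroxy-6-(2-methylbut-3-en-2-yl)-3,4-dihydro-2H-chromen-2-yl]-2,2-dimethyl-5-(3-methylbut-2-en-1-yl)-3,4-dihydro-2H-chromene-3,8-diol | C=CC(C)(C)c1cc2c(cc1O)O[C@H](c1cc(O)c3c(c1CC=C(C)C)C[C@H](O)C(C)(C)O3)CC2 | target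

**Step count and risks**
Total step count: 16. Longest linear sequence: 15 (steps 2–6, then 7–16).

The three steps most likely to fail:

Step 13. What may go wrong: migration of the prenyl group to C8 instead of C6 in ring A, or its loss as isoprene, at a late and valuable stage. Fallback: the ring-A shift is moved to the open-chain ketone 10, where the bromine next to the competing ortho carbon blocks it. Heating 10 in PhNEt2 at 190 °C should give the rearranged phenol ketone F1, which is capped with Et2NCOCl/K2CO3 as the diethylcarbamate ketone F2 (stable to fluoride and carbonate, removed by LiAlH4; ring A has no neighbouring phenoxide to which it could migrate). CBS reduction as in step 9 gives the (S)-carbinol F3, C–O coupling as in step 10 the flavan carbamate F4, TBAF the 4'-phenol F5, and propargylation as in step 12 the propargyl ether F6. Heating F6 in o-xylene at 140 °C runs the ring-D cascade alone and gives the chromene carbamate F7; epoxidation as in step 14 gives the oxirane F8, and LiAlH4 opens the oxirane and removes the carbamate, returning to the route at 20.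

Step 14. What may go wrong: oxygen transfer to the 6'-prenyl alkene in competition with the chromene, lower facial selectivity because of the substituent peri to C4'', and acid-triggered rearrangement of the benzylic oxirane. Fallback: from 18, copper-catalysed enantioselective protoboration of the styrene-type C3''=C4'' bond (CuCl, NaOtBu, a chiral bisphosphine such as Ph-BPE in the enantiomer that leads to the 3''S series, B2pin2, MeOH, THF). This does not touch isolated alkenes and places boron on C3'' (copper on benzylic C4''), giving the boronate F9. NaOH/H2O2 then replaces boron by hydroxyl with retention and hydrolyses the acetate, returning to the route at 20.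

Step 4. What may go wrong: transfer of the prenyl group through its tertiary end (allylic transposition to the branched isomer) and slow coupling next to the formyl group. Fallback: from 5, Stille coupling with allyltributylstannane (Pd(PPh3)4, DMF, 90 °C), where no such ambiguity exists, gives the allyl aldehyde F10. Cross-metathesis with 2-methylbut-2-ene (second-generation Grubbs catalyst, (H2IMes)(PCy3)Cl2Ru=CHPh, CH2Cl2, 40 °C) converts allyl into prenyl and returns to the route at 6.

**Further compounds**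
F1 | step 13 | 3-[2-bromo-4-hydroxy-5-(2-methylbut-3-en-2-yl)phenyl]-1-[ring-B aryl of 8]propan-1-one | O=C(CCc1cc(C(C)(C)C=C)c(O)cc1Br)c1cc(OCOC)c(OCOCC[Si](C)(C)C)cc1CC=C(C)C
F2 | step 13 | diethylcarbamate of F1 | O=C(CCc1cc(C(C)(C)C=C)c(OC(=O)N(CC)CC)cc1Br)c1cc(OCOC)c(OCOCC[Si](C)(C)C)cc1CC=C(C)C
F3 | step 13 | (1S)-carbinol from F2 | O[C@H](c1cc(OCOC)c(OCOCC[Si](C)(C)C)cc1CC=C(C)C)CCc1cc(C(C)(C)C=C)c(OC(=O)N(CC)CC)cc1Br
F4 | step 13 | (2S)-flavan: 7-O-diethylcarbamoyl, 6-(2-methylbut-3-en-2-yl), 3'-OMOM, 4'-OSEM, 6'-prenyl | C=CC(C)(C)c1cc2c(cc1OC(=O)N(CC)CC)O[C@H](c1cc(OCOC)c(OCOCC[Si](C)(C)C)cc1CC=C(C)C)CC2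
F5 | step 13 | 4'-phenol from F4 | C=CC(C)(C)c1cc2c(cc1OC(=O)N(CC)CC)O[C@H](c1cc(OCOC)c(O)cc1CC=C(C)C)CC2
F6 | step 13 | 4'-O-(2-methylbut-3-yn-2-yl) ether of F5 | C=CC(C)(C)c1cc2c(cc1OC(=O)N(CC)CC)O[C@H](c1cc(OCOC)c(OC(C)(C)C#C)cc1CC=C(C)C)CC2
F7 | step 13 | chromene from F6 (ring D as 2,2-dimethyl-2H-pyran, 7-O-diethylcarbamoyl) | C=CC(C)(C)c1cc2c(cc1OC(=O)N(CC)CC)O[C@H](c1cc(OCOC)c3c(c1CC=C(C)C)C=CC(C)(C)O3)CC2
F8 | step 13 | (3''S,4''S)-epoxide of F7 | C=CC(C)(C)c1cc2c(cc1OC(=O)N(CC)CC)O[C@H](c1cc(OCOC)c3c(c1CC=C(C)C)[C@@H]4O[C@@H]4C(C)(C)O3)CC2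
F9 | step 14 | (3''S)-3''-(pinacolboryl) derivative of 18 with ring D saturated | C=CC(C)(C)c1cc2c(cc1OC(C)=O)O[C@H](c1cc(OCOC)c3c(c1CC=C(C)C)C[C@H](B4OC(C)(C)C(C)(C)O4)C(C)(C)O3)CC2
F10 | step 4 | 2-allyl-5-(methoxymethoxy)-4-{[2-(trimethylsilyl)ethoxy]methoxy}benzaldehyde | O=Cc1cc(OCOC)c(OCOCC[Si](C)(C)C)cc1CC=C
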